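**Plan**

- Retrosynthesis first removes the three benzyl groups and traces the ring A methyl ester back to a dioxolane-masked formyl group. It then cuts ring B through two ring bonds, C4–C5 and C6–C1.
- The feature that allows this cut: ring B carries CO2H (C1), OH (C2), Cl (C3) and CH3 (C4) on four adjacent carbons, which map onto C3, C4, C5 and C6 of a 5-chloro-4-oxygenated 6-methyl-2-pyrone-3-carboxylate. The remaining pair, C5–H and C6–OAr, is the two-carbon unit of an aryl ethynyl ether.
- The diaryl ether oxygen is never joined to a finished arene. It arrives as the ynol ether oxygen, set on the ring A phenol with trichloroethene. The pyrone comes from a chlorinated dioxinone and dibenzyl malonate.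
- Forward order: ring A ynol ether from o-vanillin (steps 1–5), pyrone (steps 6–8), ring B by cycloaddition with loss of CO2 (step 9), then acetal to aldehyde to acid to methyl ester and hydrogenolysis (steps 10–13).
- The target has no stereocentre. The only selectivity to control is the orientation of the alkyne in the cycloaddition, set by the polarity of the two partners.

Key step: step 9

Remark: bridged lactone 18 is racemic and is written as one enantiomer; acylmalonate 15 is written in its keto form although it will be present as its sodium enolate.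

**Step 1**
Reactants: 1 o-vanillin (2-hydroxy-3-methoxybenzaldehyde)
Product: 3 2,5-dihydroxy-3-methoxybenzaldehyde, via aryl potassium sulfate 2 (not isolated)
Conditions: K2S2O8, aq KOH, 0 to 20 °C; then HCl, 90 °C
Reagents that add atoms: potassium peroxodisulfate ([K+].[K+].[O-]S(=O)(=O)OOS(=O)(=O)[O-])
Why: Elbs persulfate oxidation, in which the phenolate attacks a peroxide oxygen through its para carbon (both ortho positions are blocked by CHO and OCH3) and acid hydrolysis of the aryl sulfate frees the hydroquinone.

**Step 2**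
Reactants: 3 2,5-dihydroxy-3-methoxybenzaldehyde
Product: 4 5-(benzyloxy)-2-hydroxy-3-methoxybenzaldehyde
Conditions: BnBr (1.0 equiv), K2CO3 (1.1 equiv), DMF, 0 °C to rt, N2
Reagents that add atoms: benzyl bromide (BrCc1ccccc1)
Why: Williamson ether synthesis that should take place at the 5-hydroxyl, because the 2-hydroxyl is hydrogen-bonded to the formyl group and flanked on both sides.

**Step 3**
Reactants: 4 5-(benzyloxy)-2-hydroxy-3-methoxybenzaldehyde; 5 trichloroethene
Product: 6 5-(benzyloxy)-2-{[(E)-1,2-dichloroethenyl]oxy}-3-methoxybenzaldehyde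
Conditions: ClCH=CCl2 (2 equiv), K2CO3, DMF, 70 °C
Reagents that add atoms: none
Why: K2CO3 converts trichloroethene into dichloroethyne in the flask, the phenoxide adds to it and anti protonation gives the (E)-dichlorovinyl ether, the established entry to aryl dichlorovinyl ethers; the non-enolisable aldehyde is a spectator.

**Step 4**
Reactants: 6 5-(benzyloxy)-2-{[(E)-1,2-dichloroethenyl]oxy}-3-methoxybenzaldehyde
Product: 7 2-(5-(benzyloxy)-2-{[(E)-1,2-dichloroethenyl]oxy}-3-methoxyphenyl)-1,3-dioxolane
Conditions: HOCH2CH2OH, PPTS (cat.), toluene, reflux, Dean-Stark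
Reagents that add atoms: ethylene glycol (OCCO)
Why: Acid-catalysed acetalisation with azeotropic removal of water masks the formyl group against butyllithium, and the dichlorovinyl ether, a strongly deactivated enol ether, should tolerate the mild acid.

**Step 5**
Reactants: 7 2-(5-(benzyloxy)-2-{[(E)-1,2-dichloroethenyl]oxy}-3-methoxyphenyl)-1,3-dioxolane
Product: 10 2-[5-(benzyloxy)-2-(ethynyloxy)-3-methoxyphenyl]-1,3-dioxolane, via chloroethynyl ether 8 (not isolated), via lithium acetylide 9 (not isolated)
Conditions: n-BuLi (2.3 equiv), THF, −78 to −40 °C; H2O, −78 °C; used at once in step 9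
Reagents that add atoms: none
Why: n-BuLi removes the vinylic proton and chloride is eliminated to give 8, a second equivalent exchanges the alkynyl chlorine for lithium to give 9 and water protonates it, the standard conversion of aryl dichlorovinyl ethers into terminal ynol ethers, with acetal and ethers inert at −78 °C.

**Step 6**
Reactants: 11 2,2,6-trimethyl-4H-1,3-dioxin-4-one
Product: 12 5-chloro-2,2,6-trimethyl-4H-1,3-dioxin-4-one
Conditions: NCS, AcOH, rt to 50 °C
Reagents that add atoms: N-chlorosuccinimide (O=C1CCC(=O)N1Cl)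
Why: Electrophilic chlorination at C5, the only nucleophilic carbon of the enol-ether-type double bond of the dioxinone, fixes the chlorine next to the methyl-bearing carbon.

**Step 7**
Reactants: 12 5-chloro-2,2,6-trimethyl-4H-1,3-dioxin-4-one; 13 dibenzyl malonate
Product: 16 benzyl 5-chloro-4-hydroxy-6-methyl-2-oxo-2H-pyran-3-carboxylate, via chloroacetylketene 14 (not isolated), via acylmalonate 15 (not isolated)
Conditions: NaH (1.05 equiv), 13, toluene/DME, rt; then 12 added slowly, 110 °C; aq HCl
Reagents that add atoms: none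
Why: Retro-[4+2] fragmentation of 12 releases acetone and acylketene 14, which C-acylates the sodium enolate of 13, and the enolate of 15 lactonises onto one benzyl ester with loss of benzyl alcohol, the dioxinone version of the classical diketene-malonate synthesis of 3-alkoxycarbonyl-4-hydroxy-6-methyl-2-pyrones.

**Step 8**
Reactants: 16 benzyl 5-chloro-4-hydroxy-6-methyl-2-oxo-2H-pyran-3-carboxylate
Product: 17 benzyl 4-(benzyloxy)-5-chloro-6-methyl-2-oxo-2H-pyran-3-carboxylate
Conditions: BnOH, PPh3, DIAD, THF, 0 °C to rt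
Reagents that add atoms: benzyl alcohol (OCc1ccccc1)
Why: Mitsunobu alkylation of the acidic enol, which for 4-hydroxy-2-pyrones is known to occur on the 4-oxygen, caps the hydroxyl that would otherwise protonate the ynol ether.

**Step 9**
Reactants: 17 benzyl 4-(benzyloxy)-5-chloro-6-methyl-2-oxo-2H-pyran-3-carboxylate; 10 2-[5-(benzyloxy)-2-(ethynyloxy)-3-methoxyphenyl]-1,3-dioxolane
Product: 19 benzyl 2-(benzyloxy)-6-[4-(benzyloxy)-2-(1,3-dioxolan-2-yl)-6-methoxyphenoxy]-3-chloro-4-methylbenzoate, via bridged lactone 18 (not isolated)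
Conditions: 10 (1.5 equiv), toluene, 110 to 130 °C, sealed tube, BHT (cat.)
Reagents that add atoms: none
Why: Proposed new method: the electron-poor diene C3=C4-C5=C6 of pyrone 17 should take up the electron-rich triple bond of 10 in an inverse-electron-demand [4+2] cycloaddition that is probably asynchronous, the terminal alkyne carbon bonding to C6 ahead of closure of the oxygen-bearing carbon onto C3, and bridged lactone 18 then expels CO2 by cycloreversion to give the arene directly. The closest known reaction type is the Diels-Alder addition and decarboxylation of 3-alkoxycarbonyl-2-pyrones with ynamines and ketene acetals, which delivers ortho-heteroatom-substituted benzoates in the same orientation, whereas an aryl ethynyl ether has not been shown as the two-carbon partner. Ring B is closed as a six-membered carbocycle by this intermolecular [4+2] addition, which makes its C4-C5 and C6-C1 bonds, and no elimination is needed for aromatisation, so the aryloxy group cannot leave. No stereocentre is created in the product, because the two bridgeheads of racemic 18 turn into sp2 carbons when CO2 is lost. The one selectivity required is the orientation that puts the aryloxy group next to the ester, and it is secured by the polarity of both partners: C6 is the vinylogous acceptor terminus of the lactone carbonyl and the 3-ester, the ynol ether is nucleophilic at its CH carbon, and the malonate-type anion that develops at C3 captures the oxygen-stabilised cationic carbon. The 5-chloro and 3-ester groups offset the donor effect of the 4-benzyloxy group, and an aryl-O-C≡CH unit cannot fragment to a ketene and an alkene as alkyl ynol ethers do on heating, so 10 should last at the temperature the tetrasubstituted pyrone needs.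

**Step 10**
Reactants: 19 benzyl 2-(benzyloxy)-6-[4-(benzyloxy)-2-(1,3-dioxolan-2-yl)-6-methoxyphenoxy]-3-chloro-4-methylbenzoate
Product: 20 benzyl 2-(benzyloxy)-6-[4-(benzyloxy)-2-formyl-6-methoxyphenoxy]-3-chloro-4-methylbenzoate
Conditions: 1 M HCl, THF, rt
Reagents that add atoms: water (O)
Why: Acid-catalysed hydrolysis of the dioxolane proceeds under conditions that leave the benzyl ester, the benzyl ethers and the diaryl ether untouched.

**Step 11**
Reactants: 20 benzyl 2-(benzyloxy)-6-[4-(benzyloxy)-2-formyl-6-methoxyphenoxy]-3-chloro-4-methylbenzoate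
Product: 21 5-(benzyloxy)-2-{3-(benzyloxy)-2-[(benzyloxy)carbonyl]-4-chloro-5-methylphenoxy}-3-methoxybenzoic acid
Conditions: NaClO2, NaH2PO4, 2-methyl-2-butene, t-BuOH/H2O, rt
Reagents that add atoms: sodium chlorite ([Na+].[O-]Cl=O)
Why: Pinnick oxidation converts the hindered aryl aldehyde into the acid, and the alkene scavenger removes hypochlorous acid before it can chlorinate the electron-rich ring A.

**Step 12**
Reactants: 21 5-(benzyloxy)-2-{3-(benzyloxy)-2-[(benzyloxy)carbonyl]-4-chloro-5-methylphenoxy}-3-methoxybenzoic acid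
Product: 22 benzyl 2-(benzyloxy)-6-[4-(benzyloxy)-2-methoxy-6-(methoxycarbonyl)phenoxy]-3-chloro-4-methylbenzoate
Conditions: MeI, K2CO3, DMF, rt
Reagents that add atoms: iodomethane (CI)
Why: SN2 alkylation of the carboxylate oxygen is insensitive to the crowding around the carboxyl carbon and leaves the benzyl ester intact, so the two ester groups of the target are now differentiated.

**Step 13**
Reactants: 22 benzyl 2-(benzyloxy)-6-[4-(benzyloxy)-2-methoxy-6-(methoxycarbonyl)phenoxy]-3-chloro-4-methylbenzoate
Product: 23 isodihydromaldoxin (3-chloro-2-hydroxy-6-[4-hydroxy-2-methoxy-6-(methoxycarbonyl)phenoxy]-4-methylbenzoic acid)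
Conditions: H2 (1 atm), 10% Pd/C, EtOAc, rt, stopped after uptake of 3 equiv
Reagents that add atoms: none
Why: Catalytic hydrogenolysis cleaves the benzyl ester and both benzyl ethers, while under neutral conditions the aryl chloride, flanked by OH and CH3, should be reduced far more slowly.

**Compound list**

1 | o-vanillin (2-hydroxy-3-methoxybenzaldehyde) | COc1cccc(C=O)c1O | starting material
2 | potassium 3-formyl-4-hydroxy-5-methoxyphenyl sulfate (formed in the flask) | COc1cc(OS(=O)(=O)[O-])cc(C=O)c1O.[K+] | intermediate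
3 | 2,5-dihydroxy-3-methoxybenzaldehyde | COc1cc(O)cc(C=O)c1O | intermediate
4 | 5-(benzyloxy)-2-hydroxy-3-methoxybenzaldehyde | COc1cc(OCc2ccccc2)cc(C=O)c1O | intermediate
5 | trichloroethene | ClC=C(Cl)Cl | starting material
6 | 5-(benzyloxy)-2-{[(E)-1,2-dichloroethenyl]oxy}-3-methoxybenzaldehyde | COc1cc(OCc2ccccc2)cc(C=O)c1O/C(Cl)=C\Cl | intermediate
7 | 2-(5-(benzyloxy)-2-{[(E)-1,2-dichloroethenyl]oxy}-3-methoxyphenyl)-1,3-dioxolane | COc1cc(OCc2ccccc2)cc(C2OCCO2)c1O/C(Cl)=C\Cl | intermediate
8 | 2-{5-(benzyloxy)-2-[(chloroethynyl)oxy]-3-methoxyphenyl}-1,3-dioxolane (formed in the flask) | COc1cc(OCc2ccccc2)cc(C2OCCO2)c1OC#CCl | intermediate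
9 | lithium 2-[4-(benzyloxy)-2-(1,3-dioxolan-2-yl)-6-methoxyphenoxy]ethynide (formed in the flask) | COc1cc(OCc2ccccc2)cc(C2OCCO2)c1OC#C[Li] | intermediate
10 | 2-[5-(benzyloxy)-2-(ethynyloxy)-3-methoxyphenyl]-1,3-dioxolane | COc1cc(OCc2ccccc2)cc(C2OCCO2)c1OC#C | intermediate
11 | 2,2,6-trimethyl-4H-1,3-dioxin-4-one | CC1=CC(=O)OC(C)(C)O1 | starting material
12 | 5-chloro-2,2,6-trimethyl-4H-1,3-dioxin-4-one | CC1=C(Cl)C(=O)OC(C)(C)O1 | intermediate
13 | dibenzyl malonate | O=C(CC(=O)OCc1ccccc1)OCc1ccccc1 | starting material
14 | 2-chloro-3-oxobut-1-en-1-one, chloroacetylketene (formed in the flask) | CC(=O)C(Cl)=C=O | intermediate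
15 | dibenzyl 2-(2-chloro-3-oxobutanoyl)propanedioate, keto form, chlorine-bearing carbon configurationally labile (formed in the flask) | CC(=O)C(Cl)C(=O)C(C(=O)OCc1ccccc1)C(=O)OCc1ccccc1 | intermediate
16 | benzyl 5-chloro-4-hydroxy-6-methyl-2-oxo-2H-pyran-3-carboxylate | Cc1oc(=O)c(C(=O)OCc2ccccc2)c(O)c1Cl | intermediate
17 | benzyl 4-(benzyloxy)-5-chloro-6-methyl-2-oxo-2H-pyran-3-carboxylate | Cc1oc(=O)c(C(=O)OCc2ccccc2)c(OCc2ccccc2)c1Cl | intermediate
18 | benzyl 5-(benzyloxy)-8-[4-(benzyloxy)-2-(1,3-dioxolan-2-yl)-6-methoxyphenoxy]-6-chloro-1-methyl-3-oxo-2-oxabicyclo[2.2.2]octa-5,7-diene-4-carboxylate, racemic, one enantiomer written (formed in the flask) | C[C@@]12OC(=O)[C@@](C(=O)OCc3ccccc3)(C(OCc3ccccc3)=C1Cl)C(Oc1c(OC)cc(OCc3ccccc3)cc1C1OCCO1)=C2 | intermediate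
19 | benzyl 2-(benzyloxy)-6-[4-(benzyloxy)-2-(1,3-dioxolan-2-yl)-6-methoxyphenoxy]-3-chloro-4-methylbenzoate | O=C(OCc1ccccc1)c1c(OCc2ccccc2)c(Cl)c(C)cc1Oc1c(OC)cc(OCc2ccccc2)cc1C1OCCO1 | intermediate
20 | benzyl 2-(benzyloxy)-6-[4-(benzyloxy)-2-formyl-6-methoxyphenoxy]-3-chloro-4-methylbenzoate | O=Cc1cc(OCc2ccccc2)cc(OC)c1Oc1cc(C)c(Cl)c(OCc2ccccc2)c1C(=O)OCc1ccccc1 | intermediate
21 | 5-(benzyloxy)-2-{3-(benzyloxy)-2-[(benzyloxy)carbonyl]-4-chloro-5-methylphenoxy}-3-methoxybenzoic acid | OC(=O)c1cc(OCc2ccccc2)cc(OC)c1Oc1cc(C)c(Cl)c(OCc2ccccc2)c1C(=O)OCc1ccccc1 | intermediate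
22 | benzyl 2-(benzyloxy)-6-[4-(benzyloxy)-2-methoxy-6-(methoxycarbonyl)phenoxy]-3-chloro-4-methylbenzoate | COC(=O)c1cc(OCc2ccccc2)cc(OC)c1Oc1cc(C)c(Cl)c(OCc2ccccc2)c1C(=O)OCc1ccccc1 | intermediate
23 | isodihydromaldoxin, 3-chloro-2-hydroxy-6-[4-hydroxy-2-methoxy-6-(methoxycarbonyl)phenoxy]-4-methylbenzoic acid | COC(=O)c1cc(O)cc(OC)c1Oc1cc(C)c(Cl)c(O)c1C(=O)O | target

**Step count and risks**

Total step count: 13. Longest linear sequence: 10 steps (steps 1 to 5, then 9 to 13); the pyrone branch (steps 6 to 8) has 3 steps.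

Steps most likely to fail:

1. Step 9 (the one step that goes beyond known chemistry). The ynol ether may oligomerise on heating faster than it adds, or the donor-substituted, fully substituted pyrone may be too weak an acceptor below that temperature. The fallback forms the diaryl ether by a classical Ullmann condensation. It sets out from phenol 4 and comes back at aldehyde 20, bypassing steps 3, 4, 5, 9 and 10.
   - Commercial 2-chloro-3-methylphenol is formylated at its only free ortho position (MgCl2, Et3N, paraformaldehyde, MeCN, reflux) to 3-chloro-2-hydroxy-4-methylbenzaldehyde F1.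
   - Benzylation (BnBr, K2CO3, DMF) gives 2-(benzyloxy)-3-chloro-4-methylbenzaldehyde F2.
   - Pinnick oxidation (NaClO2, NaH2PO4, 2-methyl-2-butene) gives 2-(benzyloxy)-3-chloro-4-methylbenzoic acid F3.
   - Carboxylate-directed C–H iodination at the single free position ortho to the carboxyl group (Pd(OAc)2 cat., PhI(OAc)2, I2, DMF) gives 2-(benzyloxy)-3-chloro-6-iodo-4-methylbenzoic acid F4.
   - Ullmann condensation of F4 with phenol 4 (CuI, K2CO3, DMF, 110 °C), a coupling that the ortho carboxylate accelerates, gives 2-(benzyloxy)-6-[4-(benzyloxy)-2-formyl-6-methoxyphenoxy]-3-chloro-4-methylbenzoic acid F5.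
   - Benzylation of the carboxylate (BnBr, K2CO3, DMF) returns to 20.

2. Step 7. Self-condensation of the chloroketene, or transfer of chlorine from the chlorinated dicarbonyl stage to the malonate anion, may outrun C-acylation and ring closure. The fallback introduces chlorine after the ring is built. It sets out from dioxinone 11 and malonate 13 and comes back at pyrone 17.
   - Heating 11 with the sodium enolate of 13 (NaH, toluene, 110 °C; aq HCl) gives benzyl 4-hydroxy-6-methyl-2-oxo-2H-pyran-3-carboxylate F6.
   - Mitsunobu benzylation (BnOH, PPh3, DIAD) gives benzyl 4-(benzyloxy)-6-methyl-2-oxo-2H-pyran-3-carboxylate F7.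
   - Electrophilic chlorination of F7 at C5, its only unsubstituted ring carbon (SO2Cl2, CH2Cl2, 0 °C, or NCS with CF3CO2H), gives 17.

3. Step 5. The terminal ynol ether may hydrate or oligomerise during aqueous work-up and concentration. The fallback caps it with a silyl group so that a storable compound is purified instead. It sets out from dichlorovinyl ether 7 and comes back at ynol ether 10.
   - Acetylide 9 is generated as in step 5 and quenched with i-Pr3SiCl instead of water, giving 2-[5-(benzyloxy)-3-methoxy-2-({[tri(propan-2-yl)silyl]ethynyl}oxy)phenyl]-1,3-dioxolane F8, which can be chromatographed and kept.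
   - Treatment of F8 with Bu4NF in THF (−78 to 0 °C) just before the cycloaddition releases 10, whose dried solution is carried into step 9 without concentration.

**Further compounds**

F1 | step 9 | 3-chloro-2-hydroxy-4-methylbenzaldehyde | Cc1ccc(C=O)c(O)c1Cl
F2 | step 9 | 2-(benzyloxy)-3-chloro-4-methylbenzaldehyde | Cc1ccc(C=O)c(OCc2ccccc2)c1Cl
F3 | step 9 | 2-(benzyloxy)-3-chloro-4-methylbenzoic acid | Cc1ccc(C(=O)O)c(OCc2ccccc2)c1Cl
F4 | step 9 | 2-(benzyloxy)-3-chloro-6-iodo-4-methylbenzoic acid | Cc1cc(I)c(C(=O)O)c(OCc2ccccc2)c1Cl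
F5 | step 9 | 2-(benzyloxy)-6-[4-(benzyloxy)-2-formyl-6-methoxyphenoxy]-3-chloro-4-methylbenzoic acid | O=Cc1cc(OCc2ccccc2)cc(OC)c1Oc1cc(C)c(Cl)c(OCc2ccccc2)c1C(=O)O
F6 | step 7 | benzyl 4-hydroxy-6-methyl-2-oxo-2H-pyran-3-carboxylate | Cc1cc(O)c(C(=O)OCc2ccccc2)c(=O)o1
F7 | step 7 | benzyl 4-(benzyloxy)-6-methyl-2-oxo-2H-pyran-3-carboxylate | Cc1cc(OCc2ccccc2)c(C(=O)OCc2ccccc2)c(=O)o1
F8 | step 5 | 2-[5-(benzyloxy)-3-methoxy-2-({[tri(propan-2-yl)silyl]ethynyl}oxy)phenyl]-1,3-dioxolane | COc1cc(OCc2ccccc2)cc(C2OCCO2)c1OC#C[Si](C(C)C)(C(C)C)C(C)C
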